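All constants are made up; no experiment stands behind them.

The unit here is the mM of L held, so one L.Q counts as two.

    L + Q → L.Q (k1 = 3.6 M⁻¹ s⁻¹)
    L → X (k2 = 1.9 × 10⁻⁵ s⁻¹)
    L ⇌ E (K3 = 0.15, k3 = 0.011 s⁻¹)
    L ⇌ G (K4 = 1.7, k4 = 0.020 s⁻¹)
    D ⇌ Z (K5 = 1.2, k5 = 0.032 s⁻¹)
    G ⇌ Q (K6 = 0.49, k6 = 0.014 s⁻¹)
    E → D (k7 = 0.0085 s⁻¹)

in all of them: L 2.0 mM

| charge | time | remark |
|---|---|---|
| midnight | 1.0 min | a closed flask charged with all of it at once and left for 1.0 min |
| dawn |  | one stirred flow tank at steady state, fed with the mixture as stated, mean residence time 1.0 min |

- the set-up with the highest share of Z in all that became Z or L.Q, at the outlet or at the end ("none" if the first two lie within 2 percentage points) (midnight / dawn / none)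
- share of Z in all that became Z or L.Q, at the outlet or at the end, midnight
- share of Z in all that became Z or L.Q, at the outlet or at the end, dawn

- percentages count the L that a species holds: one L.Q counts as two
- the stated concentrations are those of everything mixed, before any reaction; amounts are the same in each set-up
- run time (midnight): 1.0 min

I take the products as a small correction on the charge, so early in the midnight flask cL stands at its charged value. Z then comes down the chain L, E, D, Z and L.Q down the chain L, G, Q, L.Q. Each chain grows with the cube of time times the product of its three constants. The last L.Q link is pseudo-first-order: the constant of L + Q times cL, doubled by the counting rule.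

| link | towards Z | towards L.Q | Z side over L.Q side |
|---|---|---|---|
| first | 0.011 s⁻¹ | 0.020 s⁻¹ | 0.550 |
| second | 0.0085 s⁻¹ | 0.014 s⁻¹ | 0.607 |
| third | 0.032 s⁻¹ | 0.0144 s⁻¹ | 2.22 |

The first row favours L.Q, with E formed more slowly than G, and so does the second. The third row turns the other way. Multiplied, the rows give 0.742: the early selectivity factor S, L held in Z per L held in L.Q. The share of Z is S over one plus S, here 42.6%. Since cL enters once, below the line, S goes with one over cL, the constants held. The run lasts longer than the lifetime of E, so for midnight I treat this as a starting value and expect less, by an amount I can't reckon by hand.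

For the dawn tank, balances without product drains give cE/cL 0.112, cG/cL 0.595 and cQ/cL 0.184, so cL is 1.06 mM. A fraction 0.425 of the D and Z pair leaves as Z. That makes the ratio 0.287 and the share 22.3%, so I commit to midnight.

The forecast, lower than my midnight starting value and higher than my tank figure, gives midnight, 37% and 25%, holding that “in the closed flask Q builds up only slowly and the early E route to Z gets a head start”.

The flask gives midnight, with 36.5% at midnight and 25.0% at dawn. In the dawn tank cL stands at 1.00 mM, lower than my figure. At midnight the final ratio is 0.575, below S, a fraction 0.775 of it. Scaled by one over cL to a midnight charge of 2.54 mM, S becomes 0.585, and the same fraction of that is 0.453, a share of 31.2%, which is 5.3 percentage points under the present one. The flask charged that way has moved 5 points.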